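The runs are simulated for substances that don't exist, noise included.

Set the partner charge against 2 starting material, since a bis adduct holds two partner, and read the ratio as the partner ceiling, the most bis adduct the partner charge can make, in percent of the starting material charged: 75.0% for these flasks, which makes partner the limiting reagent on the charges as written.

| flask | starting material | partner | remark | time |
|---|---|---|---|---|
| green | 22 mM | 33 mM | run made earlier |  |
| blue | 11 mM | 33 mM | run made earlier |  |
| amber | 16 mM | 33 mM | run made earlier |  |
| red | 22 mM | 66 mM | run made earlier |  |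
| birch | 22 mM | 33.0 mM | everything together at the start | 1.0 h |
| oak | 22 mM | 33.0 mM (fed, over 50 min) | all else is in the flask from the start; the feed brings no volume worth counting | 1.0 h |
| cedar | 22 mM (fed, over 50 min) | 33.0 mM | all else is in the flask from the start; the feed brings no volume worth counting | 1.0 h |
| larch | 22 mM (in portions, 2, over 50 min) | 33.0 mM | first portion at the start, last at 50 min | 1.0 h |

| run | time / min | bis adduct / % | single product / % |
|---|---|---|---|
| green | 2.00 | 35.1 | 32.9 |
| green | 6.00 | 51.9 | 28.5 |
| green | 10.0 | 54.5 | 27.6 |
| green | 15.0 | 54.9 | 26.8 |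
| green | 20.0 | 54.8 | 26.4 |
| green | 30.0 | 55.5 | 26.5 |
| green | 40.0 | 55.3 | 27.4 |
| blue | 2.50 | 66.2 | 22.7 |
| blue | 8.00 | 93.6 | 4.6 |
| blue | 15.0 | 97.9 | 0.5 |
| blue | 20.0 | 99.1 | 0.9 |
| blue | 30.0 | 99.3 | 0 |
| blue | 40.0 | 98.2 | 0 |
| blue | 50.0 | 99.4 | 0 |
| amber | 6.00 | 75.6 | 16.8 |
| amber | 15.0 | 88.4 | 8.2 |
| amber | 20.0 | 91.6 | 5.3 |
| amber | 30.0 | 95.2 | 3.1 |
| amber | 40.0 | 96.6 | 3.0 |
| amber | 50.0 | 97.7 | 1.9 |
| red | 4.00 | 94.0 | 4.5 |
| red | 12.0 | 98.9 | 0 |
| red | 20.0 | 99.5 | 0 |
| red | 30.0 | 99.5 | 0 |
| red | 50.0 | 99.2 | 0.1 |

(each reading ± 0.5 percentage points)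

1. the flask that comes out highest in amount of bis adduct, in percent of the starting material charged, or "all alike" when all lie within 1.5 percentage points (birch / oak / cedar / larch / all alike)
2. bis adduct at the end, in percent of the starting material charged, birch
3. bis adduct at the end, in percent of the starting material charged, oak
4. bis adduct at the end, in percent of the starting material charged, cedar
5. bis adduct at the end, in percent of the starting material charged, larch

Blue has a ceiling of 150% and ends at 99.4% bis adduct. Green has the ceiling of 75.0% and stays flat near 55.3%, lower than that ceiling.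

My rule: with the whole partner charge bound, bis adduct equals the ceiling less half of the mono adducts standing. Green then needs 39.4% mono adduct, yet its single product reads 27.4%, so 12 percentage points stays unread. The four recipes share one ceiling, so between recipes that bind their whole partner charge, less mono adduct standing means more bis adduct, and I expect cedar on top, still under 75.0%.

The forecast agrees on cedar, with 55.3% for birch, 52% for oak, 67% for cedar and 64.5% for larch. It says: “Cedar keeps SM low, so it avoids the loss and makes bis early.”

    starting material + partner → single product (k = 45.0 M⁻¹ min⁻¹)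
    starting material + partner → other mono adduct (k = 37.0 M⁻¹ min⁻¹)
    partner + single product → bis adduct (k = 23.0 M⁻¹ min⁻¹)
    partner + other mono adduct → bis adduct (k = 44.0 M⁻¹ min⁻¹)
    2 starting material → homo dimer (k = 1.60 M⁻¹ min⁻¹)

Cedar comes out highest at 67.8%, above larch at 61.3%, oak at 59.4% against the forecast's 52%, and birch at 55.4%. Oak ends with 39.8% of its charge as homo dimer and 20% of its partner left, so its partner is not wholly bound and the rule does not apply to it; it stands under the ceiling. Cedar, with 0.011% of its partner left, holds 9.19% single product and 5.14% other mono adduct, and the rule gives 67.8%. The neighbour with 13 mM of starting material has a ceiling of 127%, which leaves 21.2% of its partner over; it ends with 21.9% of its partner and 99.1% bis adduct.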